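## Retrosynthetic overview

1. Last step: hydrogenolysis of four benzyl ethers (two phenols, two carbinols). Both R centres are bought in as methyl (R)-3-hydroxybutanoate.
2. The four aryl ester C–O bonds are cut in pairs: the two (R)-3-(benzyloxy)butanoates from one catechol, the acetate/3-phenylpropanoate pair from the other, whose two hydroxyls are symmetry-equivalent.
3. The two catechol pairs are told apart by protection: one as the methylene acetal inherited from sesamol, the other as a bis-MOM ether.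
4. The two aryl–aryl bonds come from a double Suzuki–Miyaura coupling of a 4,7-dibromo-1,3-benzodioxole with [4-(benzyloxy)phenyl]boronic acid.
5. Rings: none is built. The central ring is sesamol (fourth oxygen by ortho-oxygenation), the outer rings come with the boronic acid, and the dioxole ring is only opened.

Assumption: sesamol, methyl (R)-3-hydroxybutanoate, [4-(benzyloxy)phenyl]boronic acid and 3-phenylpropanoyl chloride are taken as commercial; both carbinol centres are R, as the SMILES encodes.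

## Route

Step 1
Reactants: 1 methyl (R)-3-hydroxybutanoate
Product: 2 methyl (R)-3-(benzyloxy)butanoate
Conditions: benzyl 2,2,2-trichloroacetimidate (1.3 equiv), TfOH (5 mol %), cyclohexane/CH2Cl2 2:1, 0 °C to rt
Reagents that add atoms: benzyl 2,2,2-trichloroacetimidate, N=C(OCc1ccccc1)C(Cl)(Cl)Cl
Why: Acid-catalysed O-benzylation with a trichloroacetimidate alkylates the hydroxyl oxygen without touching the C–O stereocentre and avoids the retro-aldol and elimination pathways that basic benzylation of a beta-hydroxy ester invites.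

Step 2
Reactants: 2 methyl (R)-3-(benzyloxy)butanoate
Product: 3 (R)-3-(benzyloxy)butanoic acid
Conditions: LiOH·H2O (2 equiv), THF/H2O 3:1, 0 °C to rt; then 1 M HCl
Reagents that add atoms: lithium hydroxide, [Li+].[OH-]
Why: Ester saponification (acyl–oxygen cleavage) under cold, mild conditions leaves the beta stereocentre, which is not epimerisable, untouched and does not trigger beta-elimination of benzyl alcohol.

Step 3
Reactants: 4 sesamol (1,3-benzodioxol-5-ol)
Product: 6 1,3-benzodioxole-5,6-diol, via ortho-quinone 5 (not isolated)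
Conditions: IBX (1.1 equiv), DMF, rt, 1 h; then Na2S2O4, H2O, rt (argon)
Reagents that add atoms: IBX (2-iodoxybenzoic acid), O=C1OI(=O)(O)c2ccccc12
Why: Regioselective ortho-oxygenation of a phenol: IBX binds the phenol oxygen and delivers oxygen to the less hindered ortho carbon (C6) to give the ortho-quinone, which dithionite reduces to the catechol.

Step 4
Reactants: 6 1,3-benzodioxole-5,6-diol
Product: 7 5,6-bis(methoxymethoxy)-1,3-benzodioxole
Conditions: MOMCl (3 equiv), i-Pr2NEt (4 equiv), CH2Cl2, 0 °C to rt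
Reagents that add atoms: chloromethyl methyl ether (MOMCl), COCCl
Why: O-Alkylation of both phenols with the reactive alpha-chloro ether gives a base-stable bis-MOM ether that is orthogonal to the cyclic methylene acetal.

Step 5
Reactants: 7 5,6-bis(methoxymethoxy)-1,3-benzodioxole
Product: 8 4,7-dibromo-5,6-bis(methoxymethoxy)-1,3-benzodioxole
Conditions: NBS (2.2 equiv), MeCN, 0 °C to rt, dark
Reagents that add atoms: N-bromosuccinimide (NBS), O=C1CCC(=O)N1Br
Why: Electrophilic aromatic bromination is confined to C4 and C7, the only free ring positions, each ortho to two oxygens, and NBS in MeCN releases no acid that would strip the MOM groups.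

Step 6
Reactants: 8 4,7-dibromo-5,6-bis(methoxymethoxy)-1,3-benzodioxole; 9 [4-(benzyloxy)phenyl]boronic acid
Product: 10 4,7-bis[4-(benzyloxy)phenyl]-5,6-bis(methoxymethoxy)-1,3-benzodioxole
Conditions: 9 (2.6 equiv), Pd(OAc)2 (5 mol %), SPhos (10 mol %), K3PO4 (4 equiv), toluene/H2O 10:1, 90 °C
Reagents that add atoms: none
Why: Double Suzuki–Miyaura coupling in which zerovalent palladium carrying the bulky, electron-rich SPhos ligand inserts into the hindered C–Br bonds flanked by two oxygens, while MOM ethers, methylene acetal and benzyl ethers are stable to aqueous phosphate.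

Step 7
Reactants: 10 4,7-bis[4-(benzyloxy)phenyl]-5,6-bis(methoxymethoxy)-1,3-benzodioxole
Product: 11 4,7-bis[4-(benzyloxy)phenyl]-1,3-benzodioxole-5,6-diol
Conditions: conc. HCl (cat.), MeOH/THF 1:1, 50 °C (argon)
Reagents that add atoms: none
Why: Acid-catalysed transacetalisation to methanol removes the acyclic MOM acetals, whereas the cyclic aryl methylene acetal and the benzyl ethers do not ionise under these conditions.

Step 8
Reactants: 11 4,7-bis[4-(benzyloxy)phenyl]-1,3-benzodioxole-5,6-diol; 12 3-phenylpropanoyl chloride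
Product: 13 4,7-bis[4-(benzyloxy)phenyl]-6-hydroxy-1,3-benzodioxol-5-yl 3-phenylpropanoate
Conditions: 12 (1.0 equiv, slow addition), pyridine (3 equiv), CH2Cl2, −40 to 0 °C
Reagents that add atoms: none
Why: Nucleophilic acyl substitution (acid chloride/pyridine acylation) on a diol whose two hydroxyls are symmetry-equivalent gives one possible monoester, and the first acyl group hinders and deactivates the neighbouring hydroxyl so that one equivalent stops there.

Step 9
Reactants: 13 4,7-bis[4-(benzyloxy)phenyl]-6-hydroxy-1,3-benzodioxol-5-yl 3-phenylpropanoate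
Product: 14 6-acetoxy-4,7-bis[4-(benzyloxy)phenyl]-1,3-benzodioxol-5-yl 3-phenylpropanoate
Conditions: Ac2O (3 equiv), pyridine, DMAP (5 mol %), CH2Cl2, 0 °C to rt
Reagents that add atoms: acetic anhydride, CC(=O)OC(C)=O
Why: DMAP-catalysed acetylation (nucleophilic acyl transfer) caps the remaining hindered phenol with the smallest acyl group, and any ortho acyl migration in 13 is degenerate, so a single mixed diester results.

Step 10
Reactants: 14 6-acetoxy-4,7-bis[4-(benzyloxy)phenyl]-1,3-benzodioxol-5-yl 3-phenylpropanoate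
Product: 17 2-acetoxy-3,6-bis[4-(benzyloxy)phenyl]-4,5-dihydroxyphenyl 3-phenylpropanoate, via acetoxy acetal 15 (not isolated), via monoformate 16 (not isolated)
Conditions: Pb(OAc)4 (2.5 equiv), benzene, 80 °C; then AcOH/H2O/THF 3:1:1, rt to 40 °C
Reagents that add atoms: none
Why: Oxidative methylene-acetal cleavage, in which tetravalent lead removes hydride from the uniquely activated O–CH2–O carbon, acetate traps the dioxolanylium ion, and the resulting acyloxy orthoformate hydrolyses through the aryl formate to the catechol much faster than the aryl acetate or 3-phenylpropanoate can hydrolyse.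

Step 11
Reactants: 17 2-acetoxy-3,6-bis[4-(benzyloxy)phenyl]-4,5-dihydroxyphenyl 3-phenylpropanoate; 3 (R)-3-(benzyloxy)butanoic acid
Product: 18 4-acetoxy-3,6-bis[4-(benzyloxy)phenyl]-5-[(3-phenylpropanoyl)oxy]-1,2-phenylene bis[(3R)-3-(benzyloxy)butanoate]
Conditions: 3 (3 equiv), DCC (3.3 equiv), DMAP (0.3 equiv), CH2Cl2, 0 °C to rt
Reagents that add atoms: none
Why: Steglich esterification of both phenols with excess acid brings in the two R centres fixed in 3, which sit beta to the carbonyl and are not touched, and the existing esters cannot migrate because they are not ortho to the free hydroxyls.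

Step 12
Reactants: 18 4-acetoxy-3,6-bis[4-(benzyloxy)phenyl]-5-[(3-phenylpropanoyl)oxy]-1,2-phenylene bis[(3R)-3-(benzyloxy)butanoate]
Product: 19 curtisian V
Conditions: H2 (1 atm), Pd(OH)2/C (20 wt %), EtOAc/THF, rt
Reagents that add atoms: none
Why: Catalytic hydrogenolysis cleaves the two aryl and two secondary alkyl benzyl ethers as toluene, while the four aryl esters and the R carbinol centres are inert in a non-nucleophilic solvent.

## Compound list

1 | methyl (R)-3-hydroxybutanoate | C[C@@H](O)CC(=O)OC | starting material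
2 | methyl (R)-3-(benzyloxy)butanoate | C[C@@H](OCc1ccccc1)CC(=O)OC | intermediate
3 | (R)-3-(benzyloxy)butanoic acid | C[C@@H](OCc1ccccc1)CC(=O)O | intermediate
4 | sesamol (1,3-benzodioxol-5-ol) | Oc1ccc2OCOc2c1 | starting material
5 | 1,3-benzodioxole-5,6-dione (ortho-quinone, formed in the flask) | O=C1C(=O)C=C2OCOC2=C1 | intermediate
6 | 1,3-benzodioxole-5,6-diol | Oc1cc2OCOc2cc1O | intermediate
7 | 5,6-bis(methoxymethoxy)-1,3-benzodioxole | COCOc1cc2OCOc2cc1OCOC | intermediate
8 | 4,7-dibromo-5,6-bis(methoxymethoxy)-1,3-benzodioxole | COCOc1c(Br)c2OCOc2c(Br)c1OCOC | intermediate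
9 | [4-(benzyloxy)phenyl]boronic acid | OB(O)c1ccc(OCc2ccccc2)cc1 | starting material
10 | 4,7-bis[4-(benzyloxy)phenyl]-5,6-bis(methoxymethoxy)-1,3-benzodioxole | COCOc1c(-c2ccc(OCc3ccccc3)cc2)c2OCOc2c(-c2ccc(OCc3ccccc3)cc2)c1OCOC | intermediate
11 | 4,7-bis[4-(benzyloxy)phenyl]-1,3-benzodioxole-5,6-diol | Oc1c(-c2ccc(OCc3ccccc3)cc2)c2OCOc2c(-c2ccc(OCc3ccccc3)cc2)c1O | intermediate
12 | 3-phenylpropanoyl chloride | O=C(Cl)CCc1ccccc1 | starting material
13 | 4,7-bis[4-(benzyloxy)phenyl]-6-hydroxy-1,3-benzodioxol-5-yl 3-phenylpropanoate | O=C(CCc1ccccc1)Oc1c(-c2ccc(OCc3ccccc3)cc2)c2OCOc2c(-c2ccc(OCc3ccccc3)cc2)c1O | intermediate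
14 | 6-acetoxy-4,7-bis[4-(benzyloxy)phenyl]-1,3-benzodioxol-5-yl 3-phenylpropanoate | CC(=O)Oc1c(OC(=O)CCc2ccccc2)c(-c2ccc(OCc3ccccc3)cc2)c2OCOc2c1-c1ccc(OCc2ccccc2)cc1 | intermediate
15 | 2,6-diacetoxy-4,7-bis[4-(benzyloxy)phenyl]-1,3-benzodioxol-5-yl 3-phenylpropanoate (acetoxy acetal, racemic at C2, formed in the flask) | CC(=O)OC1Oc2c(O1)c(-c3ccc(OCc4ccccc4)cc3)c(OC(C)=O)c(OC(=O)CCc3ccccc3)c2-c2ccc(OCc3ccccc3)cc2 | intermediate
16 | 2-acetoxy-3,6-bis[4-(benzyloxy)phenyl]-5-(formyloxy)-4-hydroxyphenyl 3-phenylpropanoate (monoformate, one of two interconverting regioisomers, formed in the flask) | O=COc1c(O)c(-c2ccc(OCc3ccccc3)cc2)c(OC(C)=O)c(OC(=O)CCc2ccccc2)c1-c1ccc(OCc2ccccc2)cc1 | intermediate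
17 | 2-acetoxy-3,6-bis[4-(benzyloxy)phenyl]-4,5-dihydroxyphenyl 3-phenylpropanoate | Oc1c(O)c(-c2ccc(OCc3ccccc3)cc2)c(OC(C)=O)c(OC(=O)CCc2ccccc2)c1-c1ccc(OCc2ccccc2)cc1 | intermediate
18 | 4-acetoxy-3,6-bis[4-(benzyloxy)phenyl]-5-[(3-phenylpropanoyl)oxy]-1,2-phenylene bis[(3R)-3-(benzyloxy)butanoate] | CC(=O)Oc1c(OC(=O)CCc2ccccc2)c(-c2ccc(OCc3ccccc3)cc2)c(OC(=O)C[C@@H](C)OCc2ccccc2)c(OC(=O)C[C@@H](C)OCc2ccccc2)c1-c1ccc(OCc2ccccc2)cc1 | intermediate
19 | curtisian V, 4-acetoxy-3,6-bis(4-hydroxyphenyl)-5-[(3-phenylpropanoyl)oxy]-1,2-phenylene bis[(3R)-3-hydroxybutanoate] | CC(=O)Oc1c(OC(=O)CCc2ccccc2)c(-c2ccc(O)cc2)c(OC(=O)C[C@@H](C)O)c(OC(=O)C[C@@H](C)O)c1-c1ccc(O)cc1 | target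

## Step count and risks

Total steps: 12 (2 for the side-chain acid, 10 on the core).
Longest linear sequence: 10 steps (steps 3 to 12, from sesamol 4).

Steps most likely to fail:

Step 10, oxidative removal of the methylene acetal. Pb(OAc)4 at 80 °C may also attack the benzyl ethers, and the hydrolysis must spare two aryl esters. The fallback sets out from 9 and comes back at 18, and it never makes a methylene acetal. Boronic acid 9 is coupled twice with commercial 2,5-dibromo-3,6-dimethoxy-1,4-benzoquinone (COC1=C(Br)C(=O)C(OC)=C(Br)C1=O) under Pd(PPh3)4, K2CO3, dioxane/H2O at 90 °C to give 2,5-bis[4-(benzyloxy)phenyl]-3,6-dimethoxy-1,4-benzoquinone F1. NaOH in aqueous dioxane, then HCl, hydrolyses the two vinylogous esters to 2,5-bis[4-(benzyloxy)phenyl]-3,6-dihydroxy-1,4-benzoquinone F2. Na2S2O4 under argon reduces this to 3,6-bis[4-(benzyloxy)phenyl]benzene-1,2,4,5-tetraol F3. One equivalent of trimethyl orthoacetate (PPTS, toluene, 80 °C) ties one of the two equivalent catechol pairs into the cyclic orthoester 4,7-bis[4-(benzyloxy)phenyl]-2-methoxy-2-methyl-1,3-benzodioxole-5,6-diol F4; this step is statistical and unreacted F3 is recycled. Acid 3 with DCC/DMAP esterifies the free pair to 4,7-bis[4-(benzyloxy)phenyl]-2-methoxy-2-methyl-1,3-benzodioxole-5,6-diyl bis[(3R)-3-(benzyloxy)butanoate] F5. Aqueous AcOH/THF opens the orthoester to the monoacetate 4-acetoxy-5-hydroxy-3,6-bis[4-(benzyloxy)phenyl]-1,2-phenylene bis[(3R)-3-(benzyloxy)butanoate] F6, and 12 in pyridine acylates the last hydroxyl to give 18. The orthoester both distinguishes the two catechol pairs and delivers the acetate.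

Step 8, monoacylation of the catechol. Over-acylation to the bis(3-phenylpropanoate) and unreacted diol can erode the yield. The fallback sets out from 11 and comes back at 14; it reverses the order of the two acyl groups and enforces monoacylation through a ring. Diol 11 with trimethyl orthoacetate (PPTS, toluene, 80 °C) gives the cyclic orthoester 4,8-bis[4-(benzyloxy)phenyl]-2-methoxy-2-methylbenzo[1,2-d:4,5-d']bis[1,3]dioxole F7. Aqueous AcOH/THF opens it to exactly one acetate, 4,7-bis[4-(benzyloxy)phenyl]-6-hydroxy-1,3-benzodioxol-5-yl acetate F8. Acylation of F8 with 12 (pyridine, DMAP, CH2Cl2) then gives 14.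

Step 3, ortho-oxygenation of sesamol. The electron-rich phenol can add to its own ortho-quinone and dimerise. The fallback sets out from 4 and comes back at 6; it replaces the oxidation by C–C bond formation followed by an aryl migration. Ortho-formylation of 4 (MgCl2, Et3N, paraformaldehyde, MeCN, reflux) gives 6-hydroxy-1,3-benzodioxole-5-carbaldehyde F9. Dakin oxidation (H2O2, NaOH, H2O/THF, 0 °C, argon, then HCl) converts it through 6-hydroxy-1,3-benzodioxol-5-yl formate F10, hydrolysed in the same flask, into 6.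

## Further compounds

F1 | step 10 | 2,5-bis[4-(benzyloxy)phenyl]-3,6-dimethoxy-1,4-benzoquinone | COC1=C(c2ccc(OCc3ccccc3)cc2)C(=O)C(OC)=C(c2ccc(OCc3ccccc3)cc2)C1=O
F2 | step 10 | 2,5-bis[4-(benzyloxy)phenyl]-3,6-dihydroxy-1,4-benzoquinone | OC1=C(c2ccc(OCc3ccccc3)cc2)C(=O)C(O)=C(c2ccc(OCc3ccccc3)cc2)C1=O
F3 | step 10 | 3,6-bis[4-(benzyloxy)phenyl]benzene-1,2,4,5-tetraol | Oc1c(O)c(-c2ccc(OCc3ccccc3)cc2)c(O)c(O)c1-c1ccc(OCc2ccccc2)cc1
F4 | step 10 | 4,7-bis[4-(benzyloxy)phenyl]-2-methoxy-2-methyl-1,3-benzodioxole-5,6-diol | COC1(C)Oc2c(O1)c(-c1ccc(OCc3ccccc3)cc1)c(O)c(O)c2-c1ccc(OCc2ccccc2)cc1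
F5 | step 10 | 4,7-bis[4-(benzyloxy)phenyl]-2-methoxy-2-methyl-1,3-benzodioxole-5,6-diyl bis[(3R)-3-(benzyloxy)butanoate] | COC1(C)Oc2c(O1)c(-c1ccc(OCc3ccccc3)cc1)c(OC(=O)C[C@@H](C)OCc1ccccc1)c(OC(=O)C[C@@H](C)OCc1ccccc1)c2-c1ccc(OCc2ccccc2)cc1
F6 | step 10 | 4-acetoxy-5-hydroxy-3,6-bis[4-(benzyloxy)phenyl]-1,2-phenylene bis[(3R)-3-(benzyloxy)butanoate] | CC(=O)Oc1c(O)c(-c2ccc(OCc3ccccc3)cc2)c(OC(=O)C[C@@H](C)OCc2ccccc2)c(OC(=O)C[C@@H](C)OCc2ccccc2)c1-c1ccc(OCc2ccccc2)cc1
F7 | step 8 | 4,8-bis[4-(benzyloxy)phenyl]-2-methoxy-2-methylbenzo[1,2-d:4,5-d']bis[1,3]dioxole | COC1(C)Oc2c(O1)c(-c1ccc(OCc3ccccc3)cc1)c1OCOc1c2-c1ccc(OCc2ccccc2)cc1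
F8 | step 8 | 4,7-bis[4-(benzyloxy)phenyl]-6-hydroxy-1,3-benzodioxol-5-yl acetate | CC(=O)Oc1c(O)c(-c2ccc(OCc3ccccc3)cc2)c2OCOc2c1-c1ccc(OCc2ccccc2)cc1
F9 | step 3 | 6-hydroxy-1,3-benzodioxole-5-carbaldehyde | O=Cc1cc2OCOc2cc1O
F10 | step 3 | 6-hydroxy-1,3-benzodioxol-5-yl formate | O=COc1cc2OCOc2cc1O
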